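Target in the larch run rose steeply and then bent over, and I followed it in mM rather than in percent.

in all of them: enzyme 0.10 µM
- larch: starting material 1.5 mM; second substrate 2 mM; run made earlier
- flask: starting material 1.0 mM; second substrate 2.00 mM

larch run (percent of the starting material charged)

| time / s | target / % | starting material / % |
|---|---|---|
| 10.0 | 30.6 | 70.4 |
| 12.0 | 32.8 | 67.3 |
| 20.0 | 39.7 | 60.7 |
| 25.0 | 42.2 | 56.2 |
| 30.0 | 43.2 | 56.6 |
| 40.0 | 45.4 | 51.8 |

(scatter of a reading: 1 percentage point)

- no earlier run changes the charge of second substrate; that part of a forecast is a guess

* apparent order in second substrate when 20% of the starting material are converted (percent change of the rate of making target for one percent more second substrate charged)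

Over the first 10.0 s the larch run gained 0.0459 mM s⁻¹, between 10.0 s and 20.0 s it gained 0.0137 mM s⁻¹, and between 20.0 s and 40.0 s it gained 0.00427 mM s⁻¹. The last two slopes lie 15.0 s apart and differ by a factor of 3.21, so I took an exponential fade with a time of 12.9 s. Starting material fell by a factor of 1.36 from 10.0 s to 40.0 s, less than the slope did, so I read the fade as the enzyme wearing out. The larch run read 0.681 mM of target at 40.0 s, and the fading slope adds 0.0255 mM, giving a level near 0.706 mM. That level over the enzyme charged, 7060 as a reading with its scatter, is the turnover number, the target one enzyme makes before it is lost.

The flask holds 0.10 µM of enzyme and 2.00 mM of second substrate, like the larch run, so I expected it to stop at 0.706 mM of target, 70.6% of its charge of 1.0 mM. No earlier run changes the second substrate, and the forecast put the order at 0.7, saying “the order is a guess”. The flask gave an apparent order of −0.37.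

    starting material + enzyme ⇌ complex A (K = 1300 M⁻¹, k = 5.30 × 10⁶ M⁻¹ s⁻¹)
    complex A → enzyme + target (k = 2100 s⁻¹)
    second substrate + enzyme ⇌ complex B (K = 570 M⁻¹, k = 3.10 × 10⁷ M⁻¹ s⁻¹)
    complex B → enzyme + second product (k = 1600 s⁻¹)
    complex A → spent catalyst (k = 0.290 s⁻¹)

In the flask, second substrate took enzyme 12 times as fast as starting material at the start, each forward step counted alone, while complex A went on to target and to spent catalyst. By 0.600 min the flask held 87.8% of its catalyst as spent catalyst and 6.14% as enzyme, with target at 63.6%. By 3.00 min the flask's spent catalyst stood at >99.9% and its target at 72.4%, with 27.6% of the starting material left, a turnover number of 7240 where the larch readings had given 7060.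

(Readings and results were computed from invented constants, and the scatter is random.)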